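**Retrosynthetic overview**
- The flavanone C2–aryl bond is cut last: Pd-catalysed asymmetric 1,4-addition of [2-(4-methoxyphenyl)benzofuran-5-yl]boronic acid to 7-methoxychromone (one step from paeonol) sets the only stereocentre.
- The strategy rests on the 2-arylbenzofuran: its O1'–C2'–C3'–C3a' atoms are O1–C2–C3–C4a of 6-bromo-4'-methoxyflavanone with the carbonyl carbon C4 excised. The furan ring therefore comes from oxidative contraction of the pyranone (C4a shifts from C4 to C3), and C4 leaves later as CO2.
- The bromoflavanone comes from 5-bromo-2-hydroxyacetophenone and anisaldehyde (Claisen–Schmidt condensation, then oxa-Michael closure); the 6-bromine becomes the 5-boron handle.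
- Ring order: pyranone of the bromoflavanone (step 2), contracted to the dihydrofuran (step 3), aromatised to the furan (step 4); chromone pyranone (step 8), which becomes the chromanone ring of the target in step 9.

Key step: step 3

Assumption: the Pd/pyridine-oxazoline catalyst is taken to attack the chromone C2=C3 bond with the same facial sense as it does 3-substituted cyclohexenones, which assigns the (R)-ligand to the (S)-flavanone; if a first run shows the opposite sense, the (S)-ligand is used with no other change. Compounds 4–6 are racemic by design, since their stereocentres are erased in step 4.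

**Step 1**
Reactants: 1 1-(5-bromo-2-hydroxyphenyl)ethanone; 2 4-methoxybenzaldehyde
Product: 3 (E)-1-(5-bromo-2-hydroxyphenyl)-3-(4-methoxyphenyl)prop-2-en-1-one
Conditions: KOH (aq), EtOH, 0 °C → rt; then aq HCl
Reagents that add atoms: none
Why: Claisen–Schmidt condensation of the methyl ketone enolate with a non-enolisable aryl aldehyde, with E1cB dehydration giving the conjugated (E)-2'-hydroxychalcone.

**Step 2**
Reactants: 3 (E)-1-(5-bromo-2-hydroxyphenyl)-3-(4-methoxyphenyl)prop-2-en-1-one
Product: 4 (±)-6-bromo-2-(4-methoxyphenyl)chroman-4-one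
Conditions: 85% H3PO4, EtOH, reflux (unchanged 3 recycled)
Reagents that add atoms: none
Why: Acid-mediated intramolecular oxa-Michael addition (chalcone–flavanone isomerisation, 6-endo-trig) should proceed well because the p-anisyl group stabilises positive charge at the β-carbon; the C2 centre forms racemic, which is acceptable.

**Step 3**
Reactants: 4 (±)-6-bromo-2-(4-methoxyphenyl)chroman-4-one
Product: 6 methyl (±)-trans-5-bromo-2-(4-methoxyphenyl)-2,3-dihydro-1-benzofuran-3-carboxylate, via 2H-chromene enol ether 5 (not isolated)
Conditions: HC(OMe)3, conc. H2SO4, rt; then PhI(OAc)2 (1.1 equiv), rt → 50 °C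
Reagents that add atoms: trimethyl orthoformate, COC(OC)OC
Why: Acidic orthoformate converts the C4 ketone into enol ether 5, which attacks PhI(OAc)2 at C3 on the face anti to the equatorial C2 anisyl group, and methanol recloses the oxocarbenium ion to an α-iodanyl dimethyl ketal. The equatorial C3–I(III) bond is antiperiplanar to the ring bond C4–C4a, so the aryl carbon C4a shifts from C4 to C3 through a phenonium-like bridged transition state as iodobenzene departs, and the dimethoxycarbenium ion left at the old C4 loses a methyl group to give the ester. This is the known iodine(III) (or thallium(III)) oxidative ring contraction of flavanones in trimethyl orthoformate, a semipinacol-type 1,2-aryl shift. The dihydrofuran ring is not closed by a cyclisation but results from contraction of the pyranone, the new C3–C3a bond forming by ipso attack of the arene on C3 (3-exo-tet bridging, then opening towards C4). The new C3 stereocentre is under substrate control, since anti iodination followed by inversion in the shift places the ester trans to the C2 aryl group, which is also the thermodynamic arrangement at this epimerisable centre; it is erased in step 4. The step needs chemoselectivity for C4a migration over the C2→C3 anisyl shift (isoflavone) and over dehydrogenation (flavone): ketalisation before the oxidant is added, the equatorial C–I geometry and the ring oxygen ortho to C4a favour contraction, whereas the anisyl shift would need a diaxial C2-aryl/C3-iodane conformer.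

**Step 4**
Reactants: 6 methyl (±)-trans-5-bromo-2-(4-methoxyphenyl)-2,3-dihydro-1-benzofuran-3-carboxylate
Product: 7 methyl 5-bromo-2-(4-methoxyphenyl)-1-benzofuran-3-carboxylate
Conditions: DDQ (2 equiv), 1,4-dioxane, 100 °C
Reagents that add atoms: none
Why: DDQ dehydrogenation, in which hydride abstraction from C2 (benzylic, α to oxygen, stabilised by the p-anisyl group) and loss of the acidic C3–H next to the ester give the aromatic furan and remove both stereocentres.

**Step 5**
Reactants: 7 methyl 5-bromo-2-(4-methoxyphenyl)-1-benzofuran-3-carboxylate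
Product: 8 5-bromo-2-(4-methoxyphenyl)-1-benzofuran-3-carboxylic acid
Conditions: LiOH·H2O, THF/MeOH/H2O, 60 °C; then aq HCl
Reagents that add atoms: lithium hydroxide, [Li+].[OH-]
Why: Saponification (BAc2 ester hydrolysis) of a heteroaryl methyl ester; the aryl bromide, aryl methyl ether and benzofuran are inert to aqueous hydroxide.

**Step 6**
Reactants: 8 5-bromo-2-(4-methoxyphenyl)-1-benzofuran-3-carboxylic acid
Product: 9 5-bromo-2-(4-methoxyphenyl)-1-benzofuran
Conditions: Ag2CO3 (10 mol %), AcOH (5 mol %), DMSO, 120 °C
Reagents that add atoms: none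
Why: Silver-catalysed protodecarboxylation of a heteroaromatic acid, in which the silver carboxylate, twisted out of plane by the flanking 2-aryl group, extrudes CO2 to a C3–Ag species that is protonated; Ag(I) does not insert into the C–Br bond.

**Step 7**
Reactants: 9 5-bromo-2-(4-methoxyphenyl)-1-benzofuran
Product: 12 [2-(4-methoxyphenyl)-1-benzofuran-5-yl]boronic acid, via aryllithium 10 (not isolated), via lithium triisopropoxyborate 11 (not isolated)
Conditions: n-BuLi, THF, −78 °C; B(OiPr)3, −78 °C → rt; 1 M HCl
Reagents that add atoms: triisopropyl borate, CC(C)OB(OC(C)C)OC(C)C; water, O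
Why: Bromine–lithium exchange is faster than any deprotonation at −78 °C (C2 is blocked, C3–H is not acidic), and borylation of the aryllithium followed by acid hydrolysis gives the free boronic acid that the Pd(II) conjugate addition requires.

**Step 8**
Reactants: 13 1-(2-hydroxy-4-methoxyphenyl)ethanone (paeonol)
Product: 15 7-methoxy-4H-chromen-4-one, via enaminone 14 (not isolated)
Conditions: Me2NCH(OMe)2, 95 °C, evaporate; then conc. HCl, CH2Cl2, 40 °C
Reagents that add atoms: N,N-dimethylformamide dimethyl acetal, COC(OC)N(C)C
Why: Standard chromone synthesis: condensation of the methyl ketone with the formamide acetal gives the enaminone, and acid promotes 6-endo addition of the phenol to the β-carbon with loss of dimethylamine.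

**Step 9**
Reactants: 12 [2-(4-methoxyphenyl)-1-benzofuran-5-yl]boronic acid; 15 7-methoxy-4H-chromen-4-one (1.5 equiv)
Product: 16 (2S)-7-methoxy-2-[2-(4-methoxyphenyl)-1-benzofuran-5-yl]-2,3-dihydro-4H-chromen-4-one
Conditions: Pd(OCOCF3)2 (5 mol %), (R)-t-BuPyOx (6 mol %), NH4PF6 (30 mol %), H2O (5 equiv), ClCH2CH2Cl, 60 °C
Reagents that add atoms: none
Why: Pd(II)-catalysed asymmetric conjugate addition of an arylboronic acid to a chromone (transmetallation, enantio-determining carbopalladation of C2=C3, protonolysis of the Pd enolate), with the C2 configuration set by the chiral pyridine-oxazoline ligand and the base-free medium avoiding retro-oxa-Michael racemisation.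

**Compound list**
1 | 1-(5-bromo-2-hydroxyphenyl)ethanone | CC(=O)c1cc(Br)ccc1O | starting material
2 | 4-methoxybenzaldehyde | COc1ccc(C=O)cc1 | starting material
3 | (E)-1-(5-bromo-2-hydroxyphenyl)-3-(4-methoxyphenyl)prop-2-en-1-one | COc1ccc(/C=C/C(=O)c2cc(Br)ccc2O)cc1 | intermediate
4 | (±)-6-bromo-2-(4-methoxyphenyl)chroman-4-one | COc1ccc(C2CC(=O)c3cc(Br)ccc3O2)cc1 | intermediate
5 | (±)-6-bromo-4-methoxy-2-(4-methoxyphenyl)-2H-chromene | COC1=CC(c2ccc(OC)cc2)Oc2ccc(Br)cc12 | intermediate (not isolated)
6 | methyl (±)-trans-5-bromo-2-(4-methoxyphenyl)-2,3-dihydro-1-benzofuran-3-carboxylate (racemic, relative configuration drawn) | COC(=O)[C@@H]1c2cc(Br)ccc2O[C@H]1c1ccc(OC)cc1 | intermediate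
7 | methyl 5-bromo-2-(4-methoxyphenyl)-1-benzofuran-3-carboxylate | COC(=O)c1c(-c2ccc(OC)cc2)oc2ccc(Br)cc12 | intermediate
8 | 5-bromo-2-(4-methoxyphenyl)-1-benzofuran-3-carboxylic acid | COc1ccc(-c2oc3ccc(Br)cc3c2C(=O)O)cc1 | intermediate
9 | 5-bromo-2-(4-methoxyphenyl)-1-benzofuran | COc1ccc(-c2cc3cc(Br)ccc3o2)cc1 | intermediate
10 | [2-(4-methoxyphenyl)-1-benzofuran-5-yl]lithium | [Li]c1ccc2oc(-c3ccc(OC)cc3)cc2c1 | intermediate (not isolated)
11 | lithium triisopropoxy[2-(4-methoxyphenyl)-1-benzofuran-5-yl]borate | [Li+].CC(C)O[B-](OC(C)C)(OC(C)C)c1ccc2oc(-c3ccc(OC)cc3)cc2c1 | intermediate (not isolated)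
12 | [2-(4-methoxyphenyl)-1-benzofuran-5-yl]boronic acid | OB(O)c1ccc2oc(-c3ccc(OC)cc3)cc2c1 | intermediate
13 | 1-(2-hydroxy-4-methoxyphenyl)ethanone (paeonol) | CC(=O)c1ccc(OC)cc1O | starting material
14 | (E)-3-(dimethylamino)-1-(2-hydroxy-4-methoxyphenyl)prop-2-en-1-one | CN(C)/C=C/C(=O)c1ccc(OC)cc1O | intermediate (not isolated)
15 | 7-methoxy-4H-chromen-4-one | O=c1ccoc2cc(OC)ccc12 | intermediate
16 | (2S)-7-methoxy-2-[2-(4-methoxyphenyl)-1-benzofuran-5-yl]-2,3-dihydro-4H-chromen-4-one | COc1ccc(-c2cc3cc([C@@H]4CC(=O)c5ccc(OC)cc5O4)ccc3o2)cc1 | target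

**Step count and risks**
Total step count: 9. Longest linear sequence: 8 (steps 1–7, then 9); the chromone branch is step 8.

Steps most likely to fail:

1. Step 3 (key step). The oxidation may be diverted before the C4a shift: the anisyl group can migrate from C2 to C3 (isoflavone pathway), or the enol ether can simply lose hydrogen (flavone pathway), and the bromine meta to C4a slightly lowers its migratory aptitude. Fallback, which builds the furan by alkyne hydroalkoxylation instead: it sets out from 2. Ohira–Bestmann homologation (dimethyl (1-diazo-2-oxopropyl)phosphonate, K2CO3, MeOH, rt) should give 1-ethynyl-4-methoxybenzene F1. Sonogashira coupling with commercial 4-bromo-2-iodophenol (PdCl2(PPh3)2, CuI, Et3N, DMF, rt), selective for the C–I bond, should give 4-bromo-2-[(4-methoxyphenyl)ethynyl]phenol F2. On warming to 60–80 °C in the same copper/amine medium this is expected to close 5-endo-dig to 9. The fallback rejoins the route at 9 and replaces steps 1–6.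

2. Step 9. Carbopalladation of the electron-rich 7-methoxychromone may be slow enough for protodeboronation of 12 to compete, and facial discrimination on this acceptor may be incomplete. Fallback, which builds the flavanone by the chalcone route and resolves it: it sets out from 9 and 13. Bromine–lithium exchange (n-BuLi, THF, −78 °C) and a DMF quench should give 2-(4-methoxyphenyl)-1-benzofuran-5-carbaldehyde F3. Claisen–Schmidt condensation with paeonol 13 (KOH, EtOH) should give (E)-1-(2-hydroxy-4-methoxyphenyl)-3-[2-(4-methoxyphenyl)-1-benzofuran-5-yl]prop-2-en-1-one F4. Oxa-Michael closure (NaOAc, EtOH, reflux) should give (±)-7-methoxy-2-[2-(4-methoxyphenyl)-1-benzofuran-5-yl]chroman-4-one F5. Kinetic resolution by asymmetric transfer hydrogenation (RuCl(p-cymene)[(R,R)-TsDPEN], HCO2H/Et3N, stopped near half conversion) is expected to reduce the (2R)-enantiomer to (2R,4R)-cis-7-methoxy-2-[2-(4-methoxyphenyl)-1-benzofuran-5-yl]chroman-4-ol F6 and leave the (2S)-ketone, separable by chromatography. The catalyst antipode is assigned by analogy with aryl ketone reductions and is to be confirmed. The fallback rejoins the route at 16.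

3. Step 6. The hindered silver 3-carboxylate may not extrude CO2 at a temperature the substrate tolerates, and forcing conditions risk loss of bromine. Fallback, which decarboxylates at the sp3 stage and forms the furan double bond in the same event: it sets out from 6. Saponification (LiOH, THF/H2O, rt; then aq HCl) should give (±)-trans-5-bromo-2-(4-methoxyphenyl)-2,3-dihydro-1-benzofuran-3-carboxylic acid F7. Kochi oxidative decarboxylation (Pb(OAc)4, cat. Cu(OAc)2, pyridine, benzene, 80 °C) should generate the benzylic C3 radical, which Cu(II) oxidises with loss of the C2 proton to give 9 directly; any C3 acetate formed would eliminate to the same benzofuran on acidic work-up. The fallback rejoins the route at 9 and replaces steps 4–6.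

**Further compounds**
F1 | step 3 | 1-ethynyl-4-methoxybenzene | C#Cc1ccc(OC)cc1
F2 | step 3 | 4-bromo-2-[(4-methoxyphenyl)ethynyl]phenol | COc1ccc(C#Cc2cc(Br)ccc2O)cc1
F3 | step 9 | 2-(4-methoxyphenyl)-1-benzofuran-5-carbaldehyde | COc1ccc(-c2cc3cc(C=O)ccc3o2)cc1
F4 | step 9 | (E)-1-(2-hydroxy-4-methoxyphenyl)-3-[2-(4-methoxyphenyl)-1-benzofuran-5-yl]prop-2-en-1-one | COc1ccc(-c2cc3cc(/C=C/C(=O)c4ccc(OC)cc4O)ccc3o2)cc1
F5 | step 9 | (±)-7-methoxy-2-[2-(4-methoxyphenyl)-1-benzofuran-5-yl]chroman-4-one | COc1ccc(-c2cc3cc(C4CC(=O)c5ccc(OC)cc5O4)ccc3o2)cc1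
F6 | step 9 | (2R,4R)-cis-7-methoxy-2-[2-(4-methoxyphenyl)-1-benzofuran-5-yl]chroman-4-ol | COc1ccc(-c2cc3cc([C@H]4C[C@@H](O)c5ccc(OC)cc5O4)ccc3o2)cc1
F7 | step 6 | (±)-trans-5-bromo-2-(4-methoxyphenyl)-2,3-dihydro-1-benzofuran-3-carboxylic acid | OC(=O)[C@@H]1c2cc(Br)ccc2O[C@H]1c1ccc(OC)cc1
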